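**Plan**

- Retrosynthesis: the three O-benzyl groups are cut first, then the C2–aryl bond between ring C and ring B, then ring C itself (O1–C2 and C3–C4) back to an aryl C–H, and last the piperidine C2–C3 and N–C6 bonds back to an aldimine carbon and a four-carbon chain.
- Enabling feature: the piperidine hangs by its C2 on C6 of ring A, the carbon flanked by the C5 and C7 oxygens and para to O1, and its C3–C6 methylenes are unsubstituted. N1=C2 therefore maps onto the C=N of an aldimine of a symmetric 2,6-bis(benzyloxy)benzaldehyde, and C3–C6 onto a 4-chlorobutyl Grignard reagent (carbanion at C3, leaving group at C6).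
- Helper: a tert-butanesulfinyl group on nitrogen activates the C=N, directs the facial approach and then serves as the N-nucleophile; it is exchanged for methyl afterwards.
- Forward order: piperidine ring first by a one-pot addition/N-alkylation; the MOM ether para to the piperidine carbon then directs lithiation and acetylation, and the same oxygen closes ring C as a chromone, which fixes the 6- and not the 8-pattern; ring B is added by conjugate arylation; hydrogenolysis ends the route.
- Stereochemistry: piperidine C2 (S) from the (R)-sulfinyl auxiliary through a magnesium-chelated chair transition state; flavanone C2 (S) from a chiral pyridine–oxazoline ligand on palladium, independent of the remote first center.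

Key step: step 4

Remark: the facial sense of the pyridine–oxazoline palladium catalyst on the chromone is taken to be the same as on cyclic enones, which assigns the (R)-ligand to the 2S product; the ligand enantiomer would be exchanged if the chromone deviated.

**Route**

Step 1
Reactants: 1 3,5-bis(benzyloxy)phenol
Product: 3 2,6-bis(benzyloxy)-4-hydroxybenzaldehyde, via aryl iminium chloride 2 (not isolated)
Conditions: POCl3, DMF, MeCN, 0 °C → rt; then H2O, 50 °C
Reagents that add atoms: N,N-dimethylformamide, CN(C)C=O; water, O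
Why: Vilsmeier–Haack formylation, in which the chloroiminium ion should attack the phloroglucinol ring mainly para to the free hydroxyl (between the two benzyloxy groups), the known preference of 3,5-dialkoxyphenols, while the hydrogen-bonded ortho-formyl isomer should be separable by chromatography.

Step 2
Reactants: 3 2,6-bis(benzyloxy)-4-hydroxybenzaldehyde
Product: 4 2,6-bis(benzyloxy)-4-(methoxymethoxy)benzaldehyde
Conditions: NaH, MOMCl, DMF, 0 °C
Reagents that add atoms: chloromethyl methyl ether, COCCl
Why: Williamson O-alkylation of the acidic para-formyl phenoxide gives the MOM ether, which masks the oxygen that becomes O1 and later directs the lithiation.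

Step 3
Reactants: 4 2,6-bis(benzyloxy)-4-(methoxymethoxy)benzaldehyde; 5 (R)-2-methylpropane-2-sulfinamide
Product: 6 (R)-N-{(E)-[2,6-bis(benzyloxy)-4-(methoxymethoxy)phenyl]methylidene}-2-methylpropane-2-sulfinamide
Conditions: Ti(OEt)4, THF, 65 °C
Reagents that add atoms: (R)-2-methylpropane-2-sulfinamide (5), CC(C)(C)[S@@](=O)N
Why: Ti(OEt)4-mediated condensation (Ellman sulfinimine formation), in which the titanium alkoxide activates the hindered aldehyde and takes up the water, should give the E-aldimine.

Step 4
Reactants: 6 (R)-N-{(E)-[2,6-bis(benzyloxy)-4-(methoxymethoxy)phenyl]methylidene}-2-methylpropane-2-sulfinamide; 7 1-bromo-4-chlorobutane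
Product: 9 (2S)-2-[2,6-bis(benzyloxy)-4-(methoxymethoxy)phenyl]-1-[(R)-2-methylpropane-2-sulfinyl]piperidine, via bromomagnesium chloropentyl sulfinamide 8 (not isolated)
Conditions: 7, Mg, Et2O, rt; the resulting ClCH2CH2CH2CH2MgBr added to 6 in toluene, −60 → −20 °C; then t-BuOK, THF, 0 °C → rt
Reagents that add atoms: 1-bromo-4-chlorobutane (7), ClCCCCBr
Why: The carbanionic carbon of the Grignard reagent adds to the sulfinyl-activated C=N through a six-membered chair transition state in which magnesium bridges the sulfinyl oxygen and the transferring carbon with the tert-butyl group equatorial, and the magnesium sulfinamide 8 is then turned by t-BuOK into the more nucleophilic potassium amide, which displaces the terminal chloride. The closest known reaction types are the diastereoselective 1,2-addition of Grignard reagents to N-tert-butanesulfinyl aldimines and the base-induced cyclization of ω-chloroalkyl sulfinamides, run here as one anionic formal [4+2] annulation. The piperidine closes by a 6-exo-tet N-alkylation (N–C6), the C2–C3 bond having been made in the addition. The new stereocenter C2 is controlled by the sulfur stereocenter alone: in toluene the chelated chair should deliver carbon to the Si face of the (R)-configured E-aldimine, which is S at C2 with the priorities N > aryl > CH2 > H. The step needs C-addition to the imine before any alkylation by the chloride, and N- rather than O-alkylation of the ambident anion; the first is secured because the primary chloride is inert to the Grignard carbon at low temperature, the second because only nitrogen can close a six-membered ring. The aldimine is non-enolizable, so no α-deprotonation competes.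

Step 5
Reactants: 9 (2S)-2-[2,6-bis(benzyloxy)-4-(methoxymethoxy)phenyl]-1-[(R)-2-methylpropane-2-sulfinyl]piperidine
Product: 11 (2S)-2-[2,6-bis(benzyloxy)-4-(methoxymethoxy)phenyl]-1-methylpiperidine, via secondary amine hydrochloride 10 (not isolated)
Conditions: HCl (4 M in dioxane, 2 equiv), MeOH, 0 °C, 30 min; evaporation; then NaOAc, 37% aq. HCHO, NaBH(OAc)3, ClCH2CH2Cl, rt
Reagents that add atoms: formaldehyde, C=O
Why: Acidolysis of the N–S bond, the standard removal of a tert-butanesulfinyl group, is fast at 0 °C where the aryl MOM ether should persist, and the freed secondary amine is methylated by reductive amination without touching C2.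

Step 6
Reactants: 11 (2S)-2-[2,6-bis(benzyloxy)-4-(methoxymethoxy)phenyl]-1-methylpiperidine
Product: 13 1-{2,4-bis(benzyloxy)-6-(methoxymethoxy)-3-[(2S)-1-methylpiperidin-2-yl]phenyl}ethan-1-one, via aryllithium 12 (not isolated)
Conditions: n-BuLi, TMEDA, THF, −78 → 0 °C; then MeC(O)N(OMe)Me, −78 °C → rt
Reagents that add atoms: N-methoxy-N-methylacetamide, CC(=O)N(C)OC
Why: Directed ortho-metalation removes the ring hydrogen flanked by the MOM and benzyl ethers (two such positions, equivalent by rotation about the aryl–piperidine bond), and the aryllithium is acylated once by the Weinreb amide through its stable chelated tetrahedral adduct.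

Step 7
Reactants: 13 1-{2,4-bis(benzyloxy)-6-(methoxymethoxy)-3-[(2S)-1-methylpiperidin-2-yl]phenyl}ethan-1-one
Product: 15 5,7-bis(benzyloxy)-6-[(2S)-1-methylpiperidin-2-yl]-4H-chromen-4-one, via dimethylamino enone 14 (not isolated)
Conditions: Me2NCH(OMe)2, toluene, 100 °C; evaporation; then conc. HCl, MeOH, 50 °C
Reagents that add atoms: N,N-dimethylformamide dimethyl acetal, COC(OC)N(C)C
Why: Enaminone route to chromones, in which the methyl ketone condenses with the formamide acetal and acid then removes the MOM group so that the only free hydroxyl, the one para to the piperidine-bearing carbon, closes ring C by addition–elimination of dimethylamine and thereby fixes the 6-substitution pattern.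

Step 8
Reactants: 15 5,7-bis(benzyloxy)-6-[(2S)-1-methylpiperidin-2-yl]-4H-chromen-4-one; 16 4-(benzyloxy)phenylboronic acid
Product: 17 (2S)-5,7-bis(benzyloxy)-2-[4-(benzyloxy)phenyl]-6-[(2S)-1-methylpiperidin-2-yl]-2,3-dihydro-4H-chromen-4-one
Conditions: Pd(OCOCF3)2 (5 mol%), (R)-t-BuPyOX [(4R)-4-tert-butyl-2-(pyridin-2-yl)-4,5-dihydrooxazole] (6 mol%), NH4PF6 (30 mol%), CF3CO2H (1.1 equiv), H2O (5 equiv), ClCH2CH2Cl, 60 °C
Reagents that add atoms: 4-(benzyloxy)phenylboronic acid (16), OB(O)c1ccc(OCc2ccccc2)cc1
Why: Asymmetric conjugate addition of an arylboronic acid to a chromone under divalent palladium with a chiral pyridine–oxazoline ligand (transmetalation, enantio-determining insertion of C2=C3 into the Pd–aryl bond, protonolysis of the palladium enolate) should set the flavanone C2 as S under catalyst control, with the amine held as its trifluoroacetate so that it does not bind the metal.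

Step 9
Reactants: 17 (2S)-5,7-bis(benzyloxy)-2-[4-(benzyloxy)phenyl]-6-[(2S)-1-methylpiperidin-2-yl]-2,3-dihydro-4H-chromen-4-one
Product: 18 (2S)-5,7-dihydroxy-2-(4-hydroxyphenyl)-6-[(2S)-1-methylpiperidin-2-yl]-2,3-dihydro-4H-chromen-4-one
Conditions: H2 (1 atm), 10% Pd/C, EtOAc/MeOH, rt
Reagents that add atoms: none
Why: Hydrogenolysis of the three benzyl ethers over palladium under neutral conditions at room temperature avoids the acid or base that could open ring C (retro-oxa-Michael) or ionize the benzylic C–N bond.

**Compound list**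

1 | 3,5-bis(benzyloxy)phenol | Oc1cc(OCc2ccccc2)cc(OCc2ccccc2)c1 | starting material
2 | [2,6-bis(benzyloxy)-4-hydroxyphenyl]methylidene(dimethyl)ammonium chloride | C[N+](C)=Cc1c(OCc2ccccc2)cc(O)cc1OCc1ccccc1.[Cl-] | intermediate
3 | 2,6-bis(benzyloxy)-4-hydroxybenzaldehyde | O=Cc1c(OCc2ccccc2)cc(O)cc1OCc1ccccc1 | intermediate
4 | 2,6-bis(benzyloxy)-4-(methoxymethoxy)benzaldehyde | O=Cc1c(OCc2ccccc2)cc(OCOC)cc1OCc1ccccc1 | intermediate
5 | (R)-2-methylpropane-2-sulfinamide | CC(C)(C)[S@@](=O)N | starting material
6 | (R)-N-{(E)-[2,6-bis(benzyloxy)-4-(methoxymethoxy)phenyl]methylidene}-2-methylpropane-2-sulfinamide | CC(C)(C)[S@@](=O)/N=C/c1c(OCc2ccccc2)cc(OCOC)cc1OCc1ccccc1 | intermediate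
7 | 1-bromo-4-chlorobutane | ClCCCCBr | starting material
8 | N-bromomagnesium salt of (R)-N-{(1S)-1-[2,6-bis(benzyloxy)-4-(methoxymethoxy)phenyl]-5-chloropentyl}-2-methylpropane-2-sulfinamide | CC(C)(C)[S@@](=O)N([Mg]Br)[C@@H](CCCCCl)c1c(OCc2ccccc2)cc(OCOC)cc1OCc1ccccc1 | intermediate
9 | (2S)-2-[2,6-bis(benzyloxy)-4-(methoxymethoxy)phenyl]-1-[(R)-2-methylpropane-2-sulfinyl]piperidine | CC(C)(C)[S@@](=O)N1CCCC[C@H]1c1c(OCc2ccccc2)cc(OCOC)cc1OCc1ccccc1 | intermediate
10 | (2S)-2-[2,6-bis(benzyloxy)-4-(methoxymethoxy)phenyl]piperidine hydrochloride | Cl.N1CCCC[C@H]1c1c(OCc2ccccc2)cc(OCOC)cc1OCc1ccccc1 | intermediate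
11 | (2S)-2-[2,6-bis(benzyloxy)-4-(methoxymethoxy)phenyl]-1-methylpiperidine | CN1CCCC[C@H]1c1c(OCc2ccccc2)cc(OCOC)cc1OCc1ccccc1 | intermediate
12 | {2,4-bis(benzyloxy)-6-(methoxymethoxy)-3-[(2S)-1-methylpiperidin-2-yl]phenyl}lithium | [Li]c1c(OCOC)cc(OCc2ccccc2)c([C@@H]2CCCCN2C)c1OCc1ccccc1 | intermediate
13 | 1-{2,4-bis(benzyloxy)-6-(methoxymethoxy)-3-[(2S)-1-methylpiperidin-2-yl]phenyl}ethan-1-one | CC(=O)c1c(OCOC)cc(OCc2ccccc2)c([C@@H]2CCCCN2C)c1OCc1ccccc1 | intermediate
14 | (2E)-1-{2,4-bis(benzyloxy)-6-(methoxymethoxy)-3-[(2S)-1-methylpiperidin-2-yl]phenyl}-3-(dimethylamino)prop-2-en-1-one | CN(C)/C=C/C(=O)c1c(OCOC)cc(OCc2ccccc2)c([C@@H]2CCCCN2C)c1OCc1ccccc1 | intermediate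
15 | 5,7-bis(benzyloxy)-6-[(2S)-1-methylpiperidin-2-yl]-4H-chromen-4-one | O=c1ccoc2cc(OCc3ccccc3)c([C@@H]3CCCCN3C)c(OCc3ccccc3)c12 | intermediate
16 | 4-(benzyloxy)phenylboronic acid | OB(O)c1ccc(OCc2ccccc2)cc1 | starting material
17 | (2S)-5,7-bis(benzyloxy)-2-[4-(benzyloxy)phenyl]-6-[(2S)-1-methylpiperidin-2-yl]-2,3-dihydro-4H-chromen-4-one | CN1CCCC[C@H]1c1c(OCc3ccccc3)cc2c(c1OCc1ccccc1)C(=O)C[C@@H](c1ccc(OCc3ccccc3)cc1)O2 | intermediate
18 | (2S)-5,7-dihydroxy-2-(4-hydroxyphenyl)-6-[(2S)-1-methylpiperidin-2-yl]-2,3-dihydro-4H-chromen-4-one | CN1CCCC[C@H]1c1c(O)cc2c(c1O)C(=O)C[C@@H](c1ccc(O)cc1)O2 | target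

**Totals**

Total step count: 9. Longest linear sequence: 9 steps (1 → 18).

**Steps most likely to fail**

Step 4. The facial selectivity may erode or reverse if an ortho benzyloxy oxygen competes with the sulfinyl oxygen for magnesium and the addition goes through an open instead of a chair transition state. The hindered aldimine may also be reduced by β-hydride transfer from the primary alkyl Grignard reagent, and N-alkylation at the crowded nitrogen may be slow. The fallback sets out from 6 and comes back at 9. Compound 6 would be allylated with allyl bromide and indium powder in THF, a reagent without β-hydrogen that is expected to follow the same chelated chair model, to give (R)-N-{(1S)-1-[2,6-bis(benzyloxy)-4-(methoxymethoxy)phenyl]but-3-en-1-yl}-2-methylpropane-2-sulfinamide F1. N-Allylation (LiN(SiMe3)2, allyl bromide, DMF) would give the diene (R)-N-{(1S)-1-[2,6-bis(benzyloxy)-4-(methoxymethoxy)phenyl]but-3-en-1-yl}-2-methyl-N-(prop-2-en-1-yl)propane-2-sulfinamide F2. Ring-closing metathesis with the second-generation Grubbs catalyst (CH2Cl2, 40 °C) would close (2S)-2-[2,6-bis(benzyloxy)-4-(methoxymethoxy)phenyl]-1-[(R)-2-methylpropane-2-sulfinyl]-1,2,3,6-tetrahydropyridine F3. Diimide reduction (2-nitrobenzenesulfonylhydrazide, Et3N, CH2Cl2) would saturate the ring alkene without touching the benzyl ethers and give 9.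

Step 8. The tertiary amine may inhibit the catalyst, insertion into the electron-rich 5,7-dioxygenated chromone may be slow, the boronic acid may protodeboronate, and catalyst control may be incomplete. The fallback sets out from 13 and comes back at 17, and forms the O1–C2 bond instead of the C2–aryl bond. The MOM group of 13 would be removed (HCl, MeOH, rt) to give 1-{2,4-bis(benzyloxy)-6-hydroxy-3-[(2S)-1-methylpiperidin-2-yl]phenyl}ethan-1-one F4. Claisen–Schmidt condensation with 4-(benzyloxy)benzaldehyde (KOH, EtOH) would give the chalcone (2E)-1-{2,4-bis(benzyloxy)-6-hydroxy-3-[(2S)-1-methylpiperidin-2-yl]phenyl}-3-[4-(benzyloxy)phenyl]prop-2-en-1-one F5. Intramolecular oxa-Michael cyclization (NaOAc, EtOH, reflux), possible only through the single free hydroxyl, would give 17 together with its C2 epimer (2R)-5,7-bis(benzyloxy)-2-[4-(benzyloxy)phenyl]-6-[(2S)-1-methylpiperidin-2-yl]-2,3-dihydro-4H-chromen-4-one F6. The two are diastereomers because the piperidine center is fixed, so they would be separated by chromatography or crystallization, and F6 would be returned to the same equilibrating conditions, which touch only the flavanone center.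

Step 1. Formylation may go ortho to the hydroxyl instead of between the two benzyloxy groups, or twice. The fallback sets out from 1 and comes back at 3, and replaces electrophilic substitution by a sterically steered metalation. Phenol 1 would be silylated (chlorotri(propan-2-yl)silane, imidazole, DMF) to [3,5-bis(benzyloxy)phenoxy]tri(propan-2-yl)silane F7. n-BuLi (THF, 0 °C) should lithiate only the position between the two benzyloxy groups, because the bulky and weakly coordinating silyl ether shields its own ortho positions, and DMF would then give 2,6-bis(benzyloxy)-4-{[tri(propan-2-yl)silyl]oxy}benzaldehyde F8. Bu4NF (THF, 0 °C) would free the phenol and return to 3.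

**Further compounds**

F1 | step 4 | (R)-N-{(1S)-1-[2,6-bis(benzyloxy)-4-(methoxymethoxy)phenyl]but-3-en-1-yl}-2-methylpropane-2-sulfinamide | CC(C)(C)[S@@](=O)N[C@@H](CC=C)c1c(OCc2ccccc2)cc(OCOC)cc1OCc1ccccc1
F2 | step 4 | (R)-N-{(1S)-1-[2,6-bis(benzyloxy)-4-(methoxymethoxy)phenyl]but-3-en-1-yl}-2-methyl-N-(prop-2-en-1-yl)propane-2-sulfinamide | CC(C)(C)[S@@](=O)N(CC=C)[C@@H](CC=C)c1c(OCc2ccccc2)cc(OCOC)cc1OCc1ccccc1
F3 | step 4 | (2S)-2-[2,6-bis(benzyloxy)-4-(methoxymethoxy)phenyl]-1-[(R)-2-methylpropane-2-sulfinyl]-1,2,3,6-tetrahydropyridine | CC(C)(C)[S@@](=O)N1CC=CC[C@H]1c1c(OCc2ccccc2)cc(OCOC)cc1OCc1ccccc1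
F4 | step 8 | 1-{2,4-bis(benzyloxy)-6-hydroxy-3-[(2S)-1-methylpiperidin-2-yl]phenyl}ethan-1-one | CC(=O)c1c(O)cc(OCc2ccccc2)c([C@@H]2CCCCN2C)c1OCc1ccccc1
F5 | step 8 | (2E)-1-{2,4-bis(benzyloxy)-6-hydroxy-3-[(2S)-1-methylpiperidin-2-yl]phenyl}-3-[4-(benzyloxy)phenyl]prop-2-en-1-one | O=C(/C=C/c1ccc(OCc2ccccc2)cc1)c1c(O)cc(OCc2ccccc2)c([C@@H]2CCCCN2C)c1OCc1ccccc1
F6 | step 8 | (2R)-5,7-bis(benzyloxy)-2-[4-(benzyloxy)phenyl]-6-[(2S)-1-methylpiperidin-2-yl]-2,3-dihydro-4H-chromen-4-one | CN1CCCC[C@H]1c1c(OCc3ccccc3)cc2c(c1OCc1ccccc1)C(=O)C[C@H](c1ccc(OCc3ccccc3)cc1)O2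
F7 | step 1 | [3,5-bis(benzyloxy)phenoxy]tri(propan-2-yl)silane | CC(C)[Si](Oc1cc(OCc2ccccc2)cc(OCc2ccccc2)c1)(C(C)C)C(C)C
F8 | step 1 | 2,6-bis(benzyloxy)-4-{[tri(propan-2-yl)silyl]oxy}benzaldehyde | CC(C)[Si](Oc1cc(OCc2ccccc2)c(C=O)c(OCc2ccccc2)c1)(C(C)C)C(C)C
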